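Remark on the chemistry: the carbon labels C1–C13 of the target are kept for every intermediate (ring C1–C10, C11 on C7, C12 the lactone carbon, C13 the methyl on C11), and compounds 5 and 10 are treated as purchasable.

## Analysis of the target

CNP0226482.5 is a germacranolide: a cyclodeca-1(10),4-diene (C1–C10) trans-fused at C6–C7 to an α-methyl-γ-butyrolactone (ring oxygen on C6, carbonyl C12, C11 bearing the C13 methyl), with acetates on the allylic carbons C3 and C9. Both ring alkenes are trisubstituted and methyl-bearing, but C1=C10 is Z (C2 cis to C9) and C4=C5 is E, so the ring holds one cis and one trans cycloalkene. There are five stereocentres: 3S and 9S are remote from the rest (C3 is 1,4 to C6 across the E alkene, C9 is 1,3 to C7), and 6S, 7S, 11R form a contiguous triad. In the triad H-6 and H-7 are anti (trans-lactone) and H-7 and H-11 are syn, so the C13 methyl sits cis to C8. This is the arrangement to be set kinetically and then kept away from base. The sensitive elements are the two allylic acetates (ionisation, hydrolysis, hydride and organometallic reagents), the epimerisable C11, the 1,5-diene C10=C1–C2–C3–C4=C5 that is set up for Cope rearrangement on heating, and the tendency of such dienes to cyclise across the ring under acid. The difficulty is twofold: a ten-membered ring must be closed with two trisubstituted alkenes of opposite geometry, and C3 and C9 cannot be related to C6/C7 by substrate control. The strategy rests on the segment C9–C8–C7 with the three-carbon branch C11(C12)(C13) on C7. At the ketone/isopropenyl oxidation level this segment is a γ,δ-unsaturated ketone, C9(=O)–C8–C7–C11=C12. That is the retron of a Claisen rearrangement of a twelve-membered 2-methylene ether in which oxygen joins C9 to C12.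

## Retrosynthetic reasoning

31 to 29 via 30. The two acetate C–O bonds are cut first, and both hydroxyls are carried as TBS ethers. Acetates would not survive the hydride, organotitanium and borane reagents needed upstream, and a lactone without other acidic sites keeps an enolate-based correction at C11 available. The forward steps are a non-basic desilylation and a double acetylation.

29 to 23 via 26 and 25. The lactone C12–O bond and the C12 oxidation level are taken back to the primary alcohol 25 (through diol 26), and 25 to the isopropenyl compound 23 by removing H from C11 and OH from C12. The lactone cannot be present earlier, because C12 and C11 must be the allyl terminus of the key step, and an isopropenyl group on C7 is exactly what the sigmatropic shift leaves behind. Forward, a hydroboration has to pick the 1,1-disubstituted alkene among three and pick its face (11R), the PMB group has to come off, and the primary alcohol must be oxidised selectively so that it closes onto O-6.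

23 to 21 via 22. The C9–H bond is cut, so the C9 carbinol comes from the C9 ketone. The ketone is the direct product of the key step, and a reagent-controlled 1,2-reduction can set 9S without relying on the remote centres.

21 to 20 (key disconnection). The ring bond C7–C8 is cut and O(C9) is reconnected to C12. No other ring bond offers this: C7–C8 is the only one flanked by a carbonyl-level carbon and a carbon with a three-carbon branch. What is gained is that the strained ten-membered ring no longer has to be closed end to end, since it arises from a twelve-membered ring by contraction. The new stereocentre C7 is made next to the existing C6, where 1,2-induction can operate. The forward reaction must deliver C8 to one face of the E-C7=C11 alkene and leave the two ring alkenes alone.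

20 to 18 via 19. The exocyclic methylene (C8) is removed to give macrolactone 19, and the lactone C12–O bond is cut to give seco acid 18. The cut is placed on the alkyl C–O bond and not on the acyl C–O bond, so that the forward ring closure activates the primary allylic alcohol and never the Z-2-methyl enoic acid, whose geometry is at risk under acyl activation. C8 is then added by a non-acidic titanium methylenation.

18 to 12 and 4 via 17, 16 and 15. The C6–C7 bond between the two alkenes is cut, which splits the chain into the C1–C6/C9–C10 aldehyde 12 and the three-carbon alkenyl iodide 4. This is the convergent point. The forward addition must create 6S under catalyst control because C3 is too far away to help. The remaining moves are protecting-group and oxidation-level changes (PMB on O-6, TES off O-12, ester to acid).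

12 to 9 and 10 via 11. The C1=C10 alkene is cut by a Z-selective olefination between aldehyde 9 and phosphonate 10. C6 stays masked as its dimethyl acetal until this is done, so that only one aldehyde is present at a time.

9 to 5 via 7 and 6. The C2–C3 bond is cut, so an allyl group is added to the C3 aldehyde of 5. The terminal alkene is a masked C1 aldehyde. Forward, an enantioselective allylboration sets 3S, and the monosubstituted alkene is cleaved in the presence of the trisubstituted C4=C5 alkene, whose E geometry is bought with 5.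

4 to 1 via 3. The C11–CH3 and C7–I bonds are cut. A syn carbometalation of the alkyne 1 followed by iodination fixes the E geometry of C7=C11, which the key step needs for its stereocontrol.

## Alternatives that were turned down

Alternative 1: The C3–C4 bond is cut, leading back to the open-chain ynal A1, in which the trans-lactone, the C9 acetate and Z-C1=C10 are already present, C3 is an aldehyde and C6 carries a propynyl group (C5≡C4–CH3). In the forward step a zerovalent nickel–carbene catalyst and a trialkylsilane join the aldehyde carbon to C4 through an oxanickelacycle, giving A2 with the ring, the E-C4=C5 alkene (syn addition) and the O-3 silyl ether formed together. In its favour, one catalytic step makes the ring, an alkene of secured geometry, the C3 stereocentre and its protecting group, and only desilylation and acetylation remain. After the key step it is clearly shorter than the chosen route. Against it for this target: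
- The ten-membered ring is closed directly, against transannular strain and in competition with oligomerisation.
- The alkyne can insert in the other sense and give a nine-membered ring with an exocyclic alkene.
- 3S would rest only on the conformation of the forming ring, far from C6, C7 and C9.
- A1 carries a β,γ-unsaturated aldehyde that drifts into conjugation, and the stereotriad C6/C7/C11 plus C9 must be built on an open chain.

The chosen strategy sets C3 by reagent control in its first step and replaces the medium-ring closure by an unstrained twelve-membered lactonisation followed by an intramolecular shift. It pays for this with a longer endgame.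

Alternative 2: A transannular bond C4–C9 is added in the retrosynthetic sense, so that the ten-membered ring comes from the decalin A3 with a tertiary hydroxyl on C9, an angular methyl on C4 and a mesylate on C5. Forward, deprotonation of the C9 hydroxyl starts a Grob-type (Wharton) fragmentation: C4–C9 breaks, C9 becomes the ketone, C4=C5 forms as the mesylate leaves, and A4 results. In its favour, the fragmentation is stereospecific. The antiperiplanar C4–C9 and equatorial C5–O bonds of a trans-decalin dictate the E alkene, and Z-C1=C10 is secured because it sits in a six-membered ring beforehand. No medium ring is ever closed, and the lactone with C11 is in place, so few steps follow. On alkene geometry and on the length of the endgame this plan is stronger than the chosen one. Against it, A3 carries seven stereocentres, among them two adjacent fully substituted ring-fusion carbons that must be trans, and a secondary sulfonate wedged between the quaternary C4 and the lactone-bearing C6 beside a free tertiary alcohol. Reaching that by six-membered-ring annulation means a long linear sequence in which the risk is spread over many steps. The chosen strategy offers convergent assembly from three small pieces, with each stereocentre set by a separate, independently tunable reaction and the risk concentrated in one step.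

Alternative 3: Both ring alkenes are disconnected at once by adding the σ-bonds C1–C4 and C5–C10, which leads to the strained tricyclic photoadduct A5 (a cyclohexanone fused to a bicyclo[2.2.0]hexane). Forward, flash vacuum thermolysis breaks the central C1–C4 bond and then C5–C10, unfolding the three small rings into the ten-membered dienone A6 with the C3 acetate and the lactone already present. In its favour, the plan is extremely short and free of protecting groups, a single reagent-free step makes the ring and both trisubstituted alkenes, and A6 is two steps from the target. On step count it beats every other plan, the chosen one included. Against it: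
- The Z/E outcome at C1=C10 and C4=C5 depends on the course of a stepwise diradical cycloreversion at several hundred degrees and cannot be enforced.
- At those temperatures the product, a 1,5-diene with an allylic acetate, should undergo Cope rearrangement to a divinylcyclohexane and lose acetic acid.
- The photocycloaddition that makes A5 creates four stereocentres at once, with regiochemical and facial ambiguity.

In the chosen route the pericyclic step runs in solution at about 140 °C, and both alkene geometries are fixed beforehand by olefination and allylboration chemistry. It is longer, but every element of structure is placed by a controllable step.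

Key step: step 14

## Route

Step 1
Reactants: 1 prop-2-yn-1-ol
Product: 3 (2E)-3-iodo-2-methylprop-2-en-1-ol, via alkenylalane 2 (not isolated)
Conditions: Me3Al, Cp2ZrCl2 (0.25 equiv), CH2Cl2, 0 °C to rt; then I2, THF, −30 to 0 °C
Reagents that add atoms: trimethylaluminium C[Al](C)C; iodine II
Why: Zirconium-catalysed carboalumination (Negishi) adds methyl and aluminium syn across the alkyne with aluminium at the terminus, and iodinolysis with retention gives the E iodide (iodine trans to CH2OH), which fixes the E geometry of C7=C11.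

Step 2
Reactants: 3 (2E)-3-iodo-2-methylprop-2-en-1-ol
Product: 4 triethyl{[(2E)-3-iodo-2-methylprop-2-en-1-yl]oxy}silane
Conditions: TESCl, imidazole, CH2Cl2, 0 °C
Reagents that add atoms: chlorotriethylsilane CC[Si](Cl)(CC)CC
Why: Standard silylation; the primary TES ether tolerates tert-butyllithium at −78 °C and can later be removed in the presence of a secondary TBS ether.

Step 3
Reactants: 5 (2E)-4,4-dimethoxy-2-methylbut-2-enal
Product: 6 (4S,5E)-7,7-dimethoxy-5-methylhepta-1,5-dien-4-ol
Conditions: (−)-Ipc2BOMe [from (+)-α-pinene], allylMgBr, Et2O, 0 °C to rt; then 5, −78 °C; NaOH, H2O2 work-up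
Reagents that add atoms: allylmagnesium bromide C=CC[Mg]Br
Why: Brown allylboration through a closed chair transition state; the reagent derived from (+)-α-pinene attacks the Si face of the aldehyde, the facial sense that gives (S)-1-phenylbut-3-en-1-ol from benzaldehyde, and so sets 3S, while the acetal is inert to the basic conditions.

Step 4
Reactants: 6 (4S,5E)-7,7-dimethoxy-5-methylhepta-1,5-dien-4-ol
Product: 7 tert-butyl{[(4S,5E)-7,7-dimethoxy-5-methylhepta-1,5-dien-4-yl]oxy}dimethylsilane
Conditions: TBSCl, imidazole, DMF, rt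
Reagents that add atoms: tert-butylchlorodimethylsilane CC(C)(C)[Si](C)(C)Cl
Why: Silylation under non-Lewis-acidic conditions, so the allylic dimethyl acetal is not ionised as it could be with a silyl triflate.

Step 5
Reactants: 7 tert-butyl{[(4S,5E)-7,7-dimethoxy-5-methylhepta-1,5-dien-4-yl]oxy}dimethylsilane
Product: 9 (3S,4E)-3-[(tert-butyldimethylsilyl)oxy]-6,6-dimethoxy-4-methylhex-4-enal, via diol 8 (not isolated)
Conditions: OsO4 (2 mol %), NMO, acetone–H2O, 0 °C; then NaIO4, THF–pH 7 buffer, 0 °C
Reagents that add atoms: osmium tetroxide O=[Os](=O)(=O)=O (oxygen carrier); N-methylmorpholine N-oxide C[N+]1([O-])CCOCC1 (terminal oxygen source)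
Why: Upjohn dihydroxylation then periodate glycol cleavage; the monosubstituted alkene should react well before the trisubstituted C4=C5 alkene, which is shielded by the OTBS group and deactivated by two allylic C–O carbons (acetal and silyl ether).

Step 6
Reactants: 9 (3S,4E)-3-[(tert-butyldimethylsilyl)oxy]-6,6-dimethoxy-4-methylhex-4-enal; 10 ethyl 2-[bis(2,2,2-trifluoroethoxy)phosphoryl]propanoate
Product: 11 ethyl (2Z,5S,6E)-5-[(tert-butyldimethylsilyl)oxy]-8,8-dimethoxy-2,6-dimethylocta-2,6-dienoate
Conditions: KHMDS, 18-crown-6, THF, −78 °C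
Reagents that add atoms: none
Why: Still–Gennari variant of the Horner–Wadsworth–Emmons reaction; the electron-poor trifluoroethyl phosphonate with a dissociated potassium counter-ion eliminates quickly from the kinetic adduct and gives the Z-2-methyl enoate (C2 cis to C9), and −78 °C avoids β-elimination of the silyloxy group.

Step 7
Reactants: 11 ethyl (2Z,5S,6E)-5-[(tert-butyldimethylsilyl)oxy]-8,8-dimethoxy-2,6-dimethylocta-2,6-dienoate
Product: 12 ethyl (2Z,5S,6E)-5-[(tert-butyldimethylsilyl)oxy]-2,6-dimethyl-8-oxoocta-2,6-dienoate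
Conditions: PPTS (cat.), acetone–H2O, rt
Reagents that add atoms: water O
Why: Acid-catalysed hydrolysis of the allylic dimethyl acetal, which ionises far more readily than the secondary TBS ether is cleaved; the E enal is the stable isomer.

Step 8
Reactants: 4 triethyl{[(2E)-3-iodo-2-methylprop-2-en-1-yl]oxy}silane; 12 ethyl (2Z,5S,6E)-5-[(tert-butyldimethylsilyl)oxy]-2,6-dimethyl-8-oxoocta-2,6-dienoate
Product: 15 ethyl (2Z,5S,6E,8S,9E)-5-[(tert-butyldimethylsilyl)oxy]-8-hydroxy-2,6,10-trimethyl-11-[(triethylsilyl)oxy]undeca-2,6,9-trienoate, via alkenyllithium 13 (not isolated), via dialkenylzinc 14 (not isolated)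
Conditions: 4 (2.4 equiv), tBuLi (4.8 equiv), Et2O, −78 °C; ZnBr2 (1.2 equiv), −78 to 0 °C; N,N,N′,N′-tetraethylethylenediamine, (−)-MIB (10 mol %), toluene; then 12, −20 to 0 °C
Reagents that add atoms: none
Why: Iodine–lithium exchange with retention, transmetalation to zinc and amino-alcohol-catalysed alkenyl transfer to the aldehyde; the zinc alkoxide of (−)-MIB should send the alkenyl group to the Si face (the sense that gives (S)-alcohols from benzaldehyde and dialkylzincs), which is 6S here, the diamine ties up the lithium halides that would promote a racemic background addition, and the organozinc does not touch the enoate.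

Step 9
Reactants: 15 ethyl (2Z,5S,6E,8S,9E)-5-[(tert-butyldimethylsilyl)oxy]-8-hydroxy-2,6,10-trimethyl-11-[(triethylsilyl)oxy]undeca-2,6,9-trienoate
Product: 16 ethyl (2Z,5S,6E,8S,9E)-5-[(tert-butyldimethylsilyl)oxy]-8-[(4-methoxybenzyl)oxy]-2,6,10-trimethyl-11-[(triethylsilyl)oxy]undeca-2,6,9-trienoate
Conditions: NaH, PMBBr, Bu4NI (cat.), THF–DMF, 0 °C
Reagents that add atoms: 4-methoxybenzyl bromide COc1ccc(CBr)cc1
Why: Williamson etherification of the sodium alkoxide; basic conditions avoid ionising the doubly allylic C6–O bond, which acid-catalysed benzylation would risk, and the hindered trisubstituted enoate should be left alone at 0 °C.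

Step 10
Reactants: 16 ethyl (2Z,5S,6E,8S,9E)-5-[(tert-butyldimethylsilyl)oxy]-8-[(4-methoxybenzyl)oxy]-2,6,10-trimethyl-11-[(triethylsilyl)oxy]undeca-2,6,9-trienoate
Product: 17 ethyl (2Z,5S,6E,8S,9E)-5-[(tert-butyldimethylsilyl)oxy]-11-hydroxy-8-[(4-methoxybenzyl)oxy]-2,6,10-trimethylundeca-2,6,9-trienoate
Conditions: HF·pyridine, pyridine, THF, 0 °C
Reagents that add atoms: none
Why: Fluoride-mediated desilylation; the primary TES ether is cleaved much faster than the hindered secondary TBS ether, and the pyridine buffer keeps the bis-allylic PMB ether from ionising.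

Step 11
Reactants: 17 ethyl (2Z,5S,6E,8S,9E)-5-[(tert-butyldimethylsilyl)oxy]-11-hydroxy-8-[(4-methoxybenzyl)oxy]-2,6,10-trimethylundeca-2,6,9-trienoate
Product: 18 (2Z,5S,6E,8S,9E)-5-[(tert-butyldimethylsilyl)oxy]-11-hydroxy-8-[(4-methoxybenzyl)oxy]-2,6,10-trimethylundeca-2,6,9-trienoic acid
Conditions: LiOH, THF–MeOH–H2O, 40 °C; then 0.5 M HCl to pH 5, 0 °C
Reagents that add atoms: lithium hydroxide [Li+].[OH-]
Why: Ester saponification by acyl–oxygen cleavage; silyl and PMB ethers are stable to hydroxide, and the brief, cold acidification to pH 5 spares the bis-allylic ether.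

Step 12
Reactants: 18 (2Z,5S,6E,8S,9E)-5-[(tert-butyldimethylsilyl)oxy]-11-hydroxy-8-[(4-methoxybenzyl)oxy]-2,6,10-trimethylundeca-2,6,9-trienoic acid
Product: 19 (3Z,6S,7E,9S,10E)-6-[(tert-butyldimethylsilyl)oxy]-9-[(4-methoxybenzyl)oxy]-3,7,11-trimethyl-1-oxacyclododeca-3,7,10-trien-2-one (twelve-membered lactone; carbonyl = C9; ring oxygen on C12)
Conditions: PPh3, DIAD, toluene–THF, 0 °C to rt, slow addition of 18 (final 2 mM)
Reagents that add atoms: none
Why: Mitsunobu macrolactonisation: the primary allylic alcohol is activated as its alkoxyphosphonium ion and displaced at C12 by the carboxylate under high dilution, so the acid is never activated and the Z-2-methyl enoate cannot isomerise through an acyl-ammonium or ketene intermediate; the twelve-membered ring accommodates the s-trans ester and the two E alkenes.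

Step 13
Reactants: 19 (3Z,6S,7E,9S,10E)-6-[(tert-butyldimethylsilyl)oxy]-9-[(4-methoxybenzyl)oxy]-3,7,11-trimethyl-1-oxacyclododeca-3,7,10-trien-2-one
Product: 20 tert-butyl{[(3Z,6S,7E,9S,10E)-9-[(4-methoxybenzyl)oxy]-3,7,11-trimethyl-2-methylidene-1-oxacyclododeca-3,7,10-trien-6-yl]oxy}dimethylsilane (2-methylene ether; C8 = exocyclic CH2 on C9)
Conditions: Cp2TiMe2 (3 equiv), toluene, 70 °C, dark; filtration through basic alumina
Reagents that add atoms: dimethyltitanocene [CH3-].[CH3-].[Ti+4].c1cc[cH-]c1.c1cc[cH-]c1
Why: Petasis methylenation: Cp2TiMe2 loses methane on heating to give Cp2Ti=CH2, which adds to the only carbonyl group and cycloreverts to the enol ether and Cp2TiO; the reagent is non-acidic and aluminium-free, which suits the acid-labile 2-alkoxydiene.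

Step 14
Reactants: 20 tert-butyl{[(3Z,6S,7E,9S,10E)-9-[(4-methoxybenzyl)oxy]-3,7,11-trimethyl-2-methylidene-1-oxacyclododeca-3,7,10-trien-6-yl]oxy}dimethylsilane
Product: 21 (3S,6R,7S)-3-[(tert-butyldimethylsilyl)oxy]-6-[(4-methoxybenzyl)oxy]germacra-1(10)Z,4E,11(12)-trien-9-one [= (2Z,5S,6E,8R,9S)-5-[(tert-butyldimethylsilyl)oxy]-8-[(4-methoxybenzyl)oxy]-2,6-dimethyl-9-(prop-1-en-2-yl)cyclodeca-2,6-dien-1-one]
Conditions: toluene (0.01 M), Et3N (trace), 140 °C, sealed base-washed tube
Reagents that add atoms: none
Why: Heating triggers the [3,3]-sigmatropic (Claisen) shift of the allyl vinyl ether C8=C9–O–C12–C11=C7: C8 bonds to C7 while O–C12 breaks, which turns C9 into a ketone and C11=C12 into the isopropenyl group. The closest known reaction type is the Claisen rearrangement of 2-methylene oxacycles obtained by titanium methylenation of lactones, used here in its ring-contracting sense because the allyl unit lies inside the ring. The ten-membered carbocycle is therefore closed by contraction of the twelve-membered ether through a chair-like six-centre transition state that shares C9, O, C12, C11 and C7 with the macrocycle (C8 enters the ring; O, C12 and C11 leave it), not by end-to-end cyclisation, so no dilution is needed and the strain of the medium ring is paid for by the new C=O bond. The one new stereocentre, C7, is controlled by C6: on the E alkene the C11 methyl is cis to C6, allylic 1,3-strain holds C6–H in the alkene plane, and C8 is delivered to the C7 face opposite the PMB ether, the face on which the tether through C5 already lies, which gives the 6,7-anti arrangement of the later trans-lactone (7S). The step needs [3,3] selectivity over ionisation ([1,3] shift), over 1,5-hydrogen migration in the alkoxydiene and over Cope rearrangement of the C10=C1–C2–C3–C4=C5 diene; non-polar solvent, base-treated glass, a trace of amine and the lowest workable temperature serve the first two, and the Z,E geometry of the diene, which would force a boat Cope transition state, the third. Z-C1=C10 and E-C4=C5 lie outside the pericyclic array and keep their geometry.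

Step 15
Reactants: 21 (3S,6R,7S)-3-[(tert-butyldimethylsilyl)oxy]-6-[(4-methoxybenzyl)oxy]germacra-1(10)Z,4E,11(12)-trien-9-one
Product: 22 (3S,6R,7S,9S)-3-[(tert-butyldimethylsilyl)oxy]-6-[(4-methoxybenzyl)oxy]germacra-1(10)Z,4E,11(12)-trien-9-ol
Conditions: (R)-2-methyl-CBS-oxazaborolidine (0.5 equiv), catecholborane, toluene, −78 °C
Reagents that add atoms: none
Why: Corey–Bakshi–Shibata reduction; the ketone binds to the oxazaborolidine with the alkenyl side (C10) as the large group and hydride is delivered to the Re face, so the (R)-catalyst should give 9S (the (S)-catalyst gives (R)-carbinols from ketones with this priority pattern), and catecholborane at −78 °C reduces 1,2 without hydroborating the alkenes.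

Step 16
Reactants: 22 (3S,6R,7S,9S)-3-[(tert-butyldimethylsilyl)oxy]-6-[(4-methoxybenzyl)oxy]germacra-1(10)Z,4E,11(12)-trien-9-ol
Product: 23 (3S,6R,7S,9S)-3,9-bis[(tert-butyldimethylsilyl)oxy]-6-[(4-methoxybenzyl)oxy]germacra-1(10)Z,4E,11(12)-triene
Conditions: TBSOTf, 2,6-lutidine, CH2Cl2, −78 °C
Reagents that add atoms: tert-butyldimethylsilyl trifluoromethanesulfonate CC(C)(C)[Si](C)(C)OS(=O)(=O)C(F)(F)F
Why: Silylation of the hindered allylic carbinol with the silyl triflate; the C9 hydroxyl would otherwise be exposed to the two oxidations that follow, and a silyl ether (unlike an acetate) leaves the later lactone free of competing acidic sites.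

Step 17
Reactants: 23 (3S,6R,7S,9S)-3,9-bis[(tert-butyldimethylsilyl)oxy]-6-[(4-methoxybenzyl)oxy]germacra-1(10)Z,4E,11(12)-triene
Product: 25 (3S,6S,7S,9S,11R)-3,9-bis[(tert-butyldimethylsilyl)oxy]-6-[(4-methoxybenzyl)oxy]germacra-1(10)Z,4E-dien-12-ol, via trialkylborane 24 (not isolated)
Conditions: 9-BBN, THF, 0 °C to rt; then NaOH, H2O2, 0 °C
Reagents that add atoms: hydrogen peroxide OO
Why: Hydroboration–oxidation; 9-BBN adds boron only to C12 of the 1,1-disubstituted alkene (the trisubstituted ring alkenes are inert), and in the rotamer with C7–H in the alkene plane next to C12 the borane should approach anti to the branched C6 substituent, i.e. from the C8 side, which places the new hydrogen on C11 so as to give 11R; oxidation proceeds with retention.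

Step 18
Reactants: 25 (3S,6S,7S,9S,11R)-3,9-bis[(tert-butyldimethylsilyl)oxy]-6-[(4-methoxybenzyl)oxy]germacra-1(10)Z,4E-dien-12-ol
Product: 26 (3S,6S,7S,9S,11R)-3,9-bis[(tert-butyldimethylsilyl)oxy]germacra-1(10)Z,4E-diene-6,12-diol
Conditions: DDQ, CH2Cl2–pH 7 buffer, 0 °C
Reagents that add atoms: none
Why: Oxidative PMB cleavage (charge-transfer complex, benzylic hydride abstraction, hydrolysis of the hemiacetal); silyl ethers and the ring alkenes are untouched and the buffer prevents acid-induced transannular cyclisation.

Step 19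
Reactants: 26 (3S,6S,7S,9S,11R)-3,9-bis[(tert-butyldimethylsilyl)oxy]germacra-1(10)Z,4E-diene-6,12-diol
Product: 29 (3S,6S,7S,9S,11R)-3,9-bis[(tert-butyldimethylsilyl)oxy]germacra-1(10)Z,4E-dien-12,6-olide, via hydroxy aldehyde 27 (not isolated), via lactol 28 (not isolated)
Conditions: TEMPO (0.2 equiv), PhI(OAc)2 (3 equiv), CH2Cl2, rt
Reagents that add atoms: none
Why: Oxoammonium oxidation; the primary alcohol is oxidised selectively to the aldehyde, which is trapped by the C6 hydroxyl as the five-membered lactol and oxidised on to the trans-fused lactone, and the weakly acidic medium should not epimerise C11.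

Step 20
Reactants: 29 (3S,6S,7S,9S,11R)-3,9-bis[(tert-butyldimethylsilyl)oxy]germacra-1(10)Z,4E-dien-12,6-olide
Product: 30 (3S,6S,7S,9S,11R)-3,9-dihydroxygermacra-1(10)Z,4E-dien-12,6-olide
Conditions: HF·pyridine, pyridine, THF, 0 °C to rt
Reagents that add atoms: none
Why: Fluoride cleavage of both secondary TBS ethers under buffered, non-basic conditions, so that the lactone and the epimerisable C11 are not exposed to base and the diene not to strong acid.

Step 21
Reactants: 30 (3S,6S,7S,9S,11R)-3,9-dihydroxygermacra-1(10)Z,4E-dien-12,6-olide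
Product: 31 (3S,6S,7S,9S,11R)-3,9-diacetoxygermacra-1(10)Z,4E-dien-12,6-olide (CNP0226482.5)
Conditions: Ac2O, DMAP (cat.), pyridine, CH2Cl2, 0 °C to rt
Reagents that add atoms: acetic anhydride CC(=O)OC(C)=O
Why: DMAP-catalysed acylation of the two secondary allylic alcohols with retention at C3 and C9; the conditions are too mild to epimerise C11.

## Compound list

1 | prop-2-yn-1-ol (propargyl alcohol) | C#CCO | starting material
2 | dimethylaluminium (2E)-3-(dimethylalumanyl)-2-methylprop-2-en-1-olate | C[Al](C)OC/C(C)=C/[Al](C)C | intermediate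
3 | (2E)-3-iodo-2-methylprop-2-en-1-ol | OC/C(C)=C/I | intermediate
4 | triethyl{[(2E)-3-iodo-2-methylprop-2-en-1-yl]oxy}silane | CC[Si](CC)(CC)OC/C(C)=C/I | intermediate
5 | (2E)-4,4-dimethoxy-2-methylbut-2-enal | O=C/C(C)=C/C(OC)OC | starting material
6 | (4S,5E)-7,7-dimethoxy-5-methylhepta-1,5-dien-4-ol | COC(OC)/C=C(\C)[C@@H](O)CC=C | intermediate
7 | tert-butyl{[(4S,5E)-7,7-dimethoxy-5-methylhepta-1,5-dien-4-yl]oxy}dimethylsilane | COC(OC)/C=C(\C)[C@@H](O[Si](C)(C)C(C)(C)C)CC=C | intermediate
8 | (4S,5E)-4-[(tert-butyldimethylsilyl)oxy]-7,7-dimethoxy-5-methylhept-5-ene-1,2-diol (both C2 epimers) | COC(OC)/C=C(\C)[C@@H](O[Si](C)(C)C(C)(C)C)CC(O)CO | intermediate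
9 | (3S,4E)-3-[(tert-butyldimethylsilyl)oxy]-6,6-dimethoxy-4-methylhex-4-enal | COC(OC)/C=C(\C)[C@@H](O[Si](C)(C)C(C)(C)C)CC=O | intermediate
10 | ethyl 2-[bis(2,2,2-trifluoroethoxy)phosphoryl]propanoate | CCOC(=O)C(C)P(=O)(OCC(F)(F)F)OCC(F)(F)F | starting material
11 | ethyl (2Z,5S,6E)-5-[(tert-butyldimethylsilyl)oxy]-8,8-dimethoxy-2,6-dimethylocta-2,6-dienoate | COC(OC)/C=C(\C)[C@@H](O[Si](C)(C)C(C)(C)C)C/C=C(/C)C(=O)OCC | intermediate
12 | ethyl (2Z,5S,6E)-5-[(tert-butyldimethylsilyl)oxy]-2,6-dimethyl-8-oxoocta-2,6-dienoate | O=C/C=C(\C)[C@@H](O[Si](C)(C)C(C)(C)C)C/C=C(/C)C(=O)OCC | intermediate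
13 | {(1E)-2-methyl-3-[(triethylsilyl)oxy]prop-1-en-1-yl}lithium | CC[Si](CC)(CC)OC/C(C)=C/[Li] | intermediate
14 | bis{(1E)-2-methyl-3-[(triethylsilyl)oxy]prop-1-en-1-yl}zinc | CC[Si](CC)(CC)OC/C(C)=C/[Zn]/C=C(\C)CO[Si](CC)(CC)CC | intermediate
15 | ethyl (2Z,5S,6E,8S,9E)-5-[(tert-butyldimethylsilyl)oxy]-8-hydroxy-2,6,10-trimethyl-11-[(triethylsilyl)oxy]undeca-2,6,9-trienoate | CC[Si](CC)(CC)OC/C(C)=C/[C@H](O)/C=C(\C)[C@@H](O[Si](C)(C)C(C)(C)C)C/C=C(/C)C(=O)OCC | intermediate
16 | ethyl (2Z,5S,6E,8S,9E)-5-[(tert-butyldimethylsilyl)oxy]-8-[(4-methoxybenzyl)oxy]-2,6,10-trimethyl-11-[(triethylsilyl)oxy]undeca-2,6,9-trienoate | CC[Si](CC)(CC)OC/C(C)=C/[C@H](OCc1ccc(OC)cc1)/C=C(\C)[C@@H](O[Si](C)(C)C(C)(C)C)C/C=C(/C)C(=O)OCC | intermediate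
17 | ethyl (2Z,5S,6E,8S,9E)-5-[(tert-butyldimethylsilyl)oxy]-11-hydroxy-8-[(4-methoxybenzyl)oxy]-2,6,10-trimethylundeca-2,6,9-trienoate | OC/C(C)=C/[C@H](OCc1ccc(OC)cc1)/C=C(\C)[C@@H](O[Si](C)(C)C(C)(C)C)C/C=C(/C)C(=O)OCC | intermediate
18 | (2Z,5S,6E,8S,9E)-5-[(tert-butyldimethylsilyl)oxy]-11-hydroxy-8-[(4-methoxybenzyl)oxy]-2,6,10-trimethylundeca-2,6,9-trienoic acid | OC/C(C)=C/[C@H](OCc1ccc(OC)cc1)/C=C(\C)[C@@H](O[Si](C)(C)C(C)(C)C)C/C=C(/C)C(=O)O | intermediate
19 | (3Z,6S,7E,9S,10E)-6-[(tert-butyldimethylsilyl)oxy]-9-[(4-methoxybenzyl)oxy]-3,7,11-trimethyl-1-oxacyclododeca-3,7,10-trien-2-one (macrolactone joining C9 to O–C12) | O=C1OC/C(C)=C/[C@H](OCc2ccc(OC)cc2)/C=C(\C)[C@@H](O[Si](C)(C)C(C)(C)C)C/C=C\1C | intermediate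
20 | tert-butyl{[(3Z,6S,7E,9S,10E)-9-[(4-methoxybenzyl)oxy]-3,7,11-trimethyl-2-methylidene-1-oxacyclododeca-3,7,10-trien-6-yl]oxy}dimethylsilane (precursor of the key step) | C=C1OC/C(C)=C/[C@H](OCc2ccc(OC)cc2)/C=C(\C)[C@@H](O[Si](C)(C)C(C)(C)C)C/C=C\1C | intermediate
21 | (3S,6R,7S)-3-[(tert-butyldimethylsilyl)oxy]-6-[(4-methoxybenzyl)oxy]germacra-1(10)Z,4E,11(12)-trien-9-one (product of the key step; C6 reads R only because the isopropenyl-bearing C7 outranks C5, the spatial arrangement is that of 6S in the target) | O=C1C[C@@H](C(C)=C)[C@@H](/C=C(\C)[C@@H](O[Si](C)(C)C(C)(C)C)C/C=C\1C)OCc2ccc(OC)cc2 | intermediate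
22 | (3S,6R,7S,9S)-3-[(tert-butyldimethylsilyl)oxy]-6-[(4-methoxybenzyl)oxy]germacra-1(10)Z,4E,11(12)-trien-9-ol | O[C@H]1C[C@@H](C(C)=C)[C@@H](/C=C(\C)[C@@H](O[Si](C)(C)C(C)(C)C)C/C=C\1C)OCc2ccc(OC)cc2 | intermediate
23 | (3S,6R,7S,9S)-3,9-bis[(tert-butyldimethylsilyl)oxy]-6-[(4-methoxybenzyl)oxy]germacra-1(10)Z,4E,11(12)-triene | CC(C)(C)[Si](C)(C)O[C@H]1C[C@@H](C(C)=C)[C@@H](/C=C(\C)[C@@H](O[Si](C)(C)C(C)(C)C)C/C=C\1C)OCc2ccc(OC)cc2 | intermediate
24 | 9-{(3S,6S,7S,9S)-3,9-bis[(tert-butyldimethylsilyl)oxy]-6-[(4-methoxybenzyl)oxy]germacra-1(10)Z,4E-dien-12-yl}-9-borabicyclo[3.3.1]nonane (C11 arranged as in 25) | CC(C)(C)[Si](C)(C)O[C@H]1C[C@@H]([C@@H](C)CB2C3CCCC2CCC3)[C@@H](/C=C(\C)[C@@H](O[Si](C)(C)C(C)(C)C)C/C=C\1C)OCc4ccc(OC)cc4 | intermediate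
25 | (3S,6S,7S,9S,11R)-3,9-bis[(tert-butyldimethylsilyl)oxy]-6-[(4-methoxybenzyl)oxy]germacra-1(10)Z,4E-dien-12-ol | CC(C)(C)[Si](C)(C)O[C@H]1C[C@@H]([C@@H](C)CO)[C@@H](/C=C(\C)[C@@H](O[Si](C)(C)C(C)(C)C)C/C=C\1C)OCc2ccc(OC)cc2 | intermediate
26 | (3S,6S,7S,9S,11R)-3,9-bis[(tert-butyldimethylsilyl)oxy]germacra-1(10)Z,4E-diene-6,12-diol | CC(C)(C)[Si](C)(C)O[C@H]1C[C@@H]([C@@H](C)CO)[C@@H](/C=C(\C)[C@@H](O[Si](C)(C)C(C)(C)C)C/C=C\1C)O | intermediate
27 | (3S,6S,7S,9S,11R)-3,9-bis[(tert-butyldimethylsilyl)oxy]-6-hydroxygermacra-1(10)Z,4E-dien-12-al | CC(C)(C)[Si](C)(C)O[C@H]1C[C@@H]([C@@H](C)C=O)[C@@H](/C=C(\C)[C@@H](O[Si](C)(C)C(C)(C)C)C/C=C\1C)O | intermediate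
28 | (3S,6S,7S,9S,11R)-3,9-bis[(tert-butyldimethylsilyl)oxy]-6,12-epoxygermacra-1(10)Z,4E-dien-12-ol (lactol, both C12 epimers) | CC(C)(C)[Si](C)(C)O[C@H]1C[C@@H]2[C@@H](/C=C(\C)[C@@H](O[Si](C)(C)C(C)(C)C)C/C=C\1C)OC(O)[C@@H]2C | intermediate
29 | (3S,6S,7S,9S,11R)-3,9-bis[(tert-butyldimethylsilyl)oxy]germacra-1(10)Z,4E-dien-12,6-olide | CC(C)(C)[Si](C)(C)O[C@H]1C[C@@H]2[C@@H](/C=C(\C)[C@@H](O[Si](C)(C)C(C)(C)C)C/C=C\1C)OC(=O)[C@@H]2C | intermediate
30 | (3S,6S,7S,9S,11R)-3,9-dihydroxygermacra-1(10)Z,4E-dien-12,6-olide | O[C@H]1C[C@@H]2[C@@H](/C=C(\C)[C@@H](O)C/C=C\1C)OC(=O)[C@@H]2C | intermediate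
31 | (3S,6S,7S,9S,11R)-3,9-diacetoxygermacra-1(10)Z,4E-dien-12,6-olide (CNP0226482.5) | CC(=O)O[C@H]1C[C@@H]2[C@@H](/C=C(\C)[C@@H](OC(C)=O)C/C=C\1C)OC(=O)[C@@H]2C | target

## Step count and risk

Total step count: 21 steps. Longest linear sequence: 19 steps (from 5 through steps 3–21); the iodide 4 is made in a two-step branch (steps 1–2) and joins at step 8.

Steps least certain to work:

Step 14 (key step). The thermal window may not separate the [3,3] shift from other processes. These are 1,5-hydrogen migration from C2 to C8 within the Z-configured alkoxydiene, and Cope rearrangement of the C10=C1–C2–C3–C4=C5 unit in 20 or 21, which the C3 silyloxy group would make irreversible. Trace acid can also hydrolyse or isomerise the enol ether, and a strained or boat-like transition state could erode the facial selectivity at C7. Fallback: starting from 20, thermal activation is replaced by charge acceleration with iBu3Al in CH2Cl2 at −78 °C. The aluminium-bound ether should rearrange at low temperature, and the C9 ketone is reduced in the same flask by β-hydride transfer from an isobutyl group. This gives (3S,6R,7S)-3-[(tert-butyldimethylsilyl)oxy]-6-[(4-methoxybenzyl)oxy]germacra-1(10)Z,4E,11(12)-trien-9-ol as a mixture of C9 epimers F1. Oxidation of the mixture with Dess–Martin periodinane (NaHCO3 buffer) returns to 21; the 9S component is 22 itself.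

Step 8. Facial selectivity at C6 may be insufficient: the C3 centre is too remote to help, the enal is β,β-disubstituted, and a halide-promoted background addition gives the C6 epimer. Fallback: from 4 and 12 directly, without an organolithium, a Nozaki–Hiyama–Kishi coupling (CrCl2, catalytic NiCl2, a chiral oxazoline–sulfonamide ligand, THF–MeCN) forms the same bond through an alkenylchromium species under ligand control and returns at 15. No new compound is needed.

Step 12. Oligomerisation, or SN2′ attack and elimination at the activated allylic alcohol, may outrun closure of a ring that holds three trisubstituted alkenes. Fallback: the macrocycle is closed at C6–C7 instead of at the ester. From 11, saponification gives (2Z,5S,6E)-5-[(tert-butyldimethylsilyl)oxy]-8,8-dimethoxy-2,6-dimethylocta-2,6-dienoic acid F2. Intermolecular Mitsunobu esterification with 3 gives the (2E)-3-iodo-2-methylprop-2-en-1-yl ester F3, and acetal hydrolysis (PPTS, wet acetone) gives the aldehyde ester F4. An intramolecular Nozaki–Hiyama–Kishi reaction (CrCl2, catalytic NiCl2, chiral sulfonamide ligand, high dilution) closes the twelve-membered ring to the C6 carbinol (3Z,6S,7E,9S,10E)-6-[(tert-butyldimethylsilyl)oxy]-9-hydroxy-3,7,11-trimethyl-1-oxacyclododeca-3,7,10-trien-2-one F5. Benzylation with 4-methoxybenzyl trichloroacetimidate and catalytic La(OTf)3 returns to 19, bypassing 15–18.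

Step 15. The ring conformation may expose only one face of the C9 carbonyl (peripheral attack) and override the catalyst, or conjugate reduction may compete. Fallback: from 21, a Luche reduction (NaBH4, CeCl3, MeOH) is used to take the ring-controlled product. If this is the 9R carbinol (3S,6R,7S,9R)-3-[(tert-butyldimethylsilyl)oxy]-6-[(4-methoxybenzyl)oxy]germacra-1(10)Z,4E,11(12)-trien-9-ol F6, it is inverted by a Mitsunobu reaction with 4-nitrobenzoic acid to the 9S 4-nitrobenzoate F7. Methanolysis (K2CO3, MeOH) returns to 22.

Step 17. The conformation of the ten-membered ring may override the acyclic model, so that the borane attacks the other face of the isopropenyl group and 11S results. Fallback: C11 is set at the lactone stage instead. From 23, the 11S alcohol (3S,6S,7S,9S,11S)-3,9-bis[(tert-butyldimethylsilyl)oxy]-6-[(4-methoxybenzyl)oxy]germacra-1(10)Z,4E-dien-12-ol F8 is carried through DDQ cleavage to the 11S diol F9 and through TEMPO/PhI(OAc)2 oxidation to the 11S lactone F10. Deprotonation with LDA at −78 °C and kinetic protonation of the lactone enolate with 2,6-di-tert-butyl-4-methylphenol should deliver the proton anti to C8 and return to 29. This is possible because 29 has no other acidic site.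

Further compounds

F1 | step 14 | (3S,6R,7S)-3-[(tert-butyldimethylsilyl)oxy]-6-[(4-methoxybenzyl)oxy]germacra-1(10)Z,4E,11(12)-trien-9-ol, both C9 epimers | OC1C[C@@H](C(C)=C)[C@@H](/C=C(\C)[C@@H](O[Si](C)(C)C(C)(C)C)C/C=C\1C)OCc2ccc(OC)cc2
F0 | step 8 | none | none
F2 | step 12 | (2Z,5S,6E)-5-[(tert-butyldimethylsilyl)oxy]-8,8-dimethoxy-2,6-dimethylocta-2,6-dienoic acid | COC(OC)/C=C(\C)[C@@H](O[Si](C)(C)C(C)(C)C)C/C=C(/C)C(=O)O
F3 | step 12 | (2E)-3-iodo-2-methylprop-2-en-1-yl (2Z,5S,6E)-5-[(tert-butyldimethylsilyl)oxy]-8,8-dimethoxy-2,6-dimethylocta-2,6-dienoate | COC(OC)/C=C(\C)[C@@H](O[Si](C)(C)C(C)(C)C)C/C=C(/C)C(=O)OC/C(C)=C/I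
F4 | step 12 | (2E)-3-iodo-2-methylprop-2-en-1-yl (2Z,5S,6E)-5-[(tert-butyldimethylsilyl)oxy]-2,6-dimethyl-8-oxoocta-2,6-dienoate | O=C/C=C(\C)[C@@H](O[Si](C)(C)C(C)(C)C)C/C=C(/C)C(=O)OC/C(C)=C/I
F5 | step 12 | (3Z,6S,7E,9S,10E)-6-[(tert-butyldimethylsilyl)oxy]-9-hydroxy-3,7,11-trimethyl-1-oxacyclododeca-3,7,10-trien-2-one | O=C1OC/C(C)=C/[C@H](O)/C=C(\C)[C@@H](O[Si](C)(C)C(C)(C)C)C/C=C\1C
F6 | step 15 | (3S,6R,7S,9R)-3-[(tert-butyldimethylsilyl)oxy]-6-[(4-methoxybenzyl)oxy]germacra-1(10)Z,4E,11(12)-trien-9-ol | O[C@@H]1C[C@@H](C(C)=C)[C@@H](/C=C(\C)[C@@H](O[Si](C)(C)C(C)(C)C)C/C=C\1C)OCc2ccc(OC)cc2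
F7 | step 15 | (3S,6R,7S,9S)-3-[(tert-butyldimethylsilyl)oxy]-6-[(4-methoxybenzyl)oxy]germacra-1(10)Z,4E,11(12)-trien-9-yl 4-nitrobenzoate | O=C(O[C@H]1C[C@@H](C(C)=C)[C@@H](/C=C(\C)[C@@H](O[Si](C)(C)C(C)(C)C)C/C=C\1C)OCc2ccc(OC)cc2)c3ccc([N+](=O)[O-])cc3
F8 | step 17 | (3S,6S,7S,9S,11S)-3,9-bis[(tert-butyldimethylsilyl)oxy]-6-[(4-methoxybenzyl)oxy]germacra-1(10)Z,4E-dien-12-ol | CC(C)(C)[Si](C)(C)O[C@H]1C[C@@H]([C@H](C)CO)[C@@H](/C=C(\C)[C@@H](O[Si](C)(C)C(C)(C)C)C/C=C\1C)OCc2ccc(OC)cc2
F9 | step 17 | (3S,6S,7S,9S,11S)-3,9-bis[(tert-butyldimethylsilyl)oxy]germacra-1(10)Z,4E-diene-6,12-diol | CC(C)(C)[Si](C)(C)O[C@H]1C[C@@H]([C@H](C)CO)[C@@H](/C=C(\C)[C@@H](O[Si](C)(C)C(C)(C)C)C/C=C\1C)O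
F10 | step 17 | (3S,6S,7S,9S,11S)-3,9-bis[(tert-butyldimethylsilyl)oxy]germacra-1(10)Z,4E-dien-12,6-olide | CC(C)(C)[Si](C)(C)O[C@H]1C[C@@H]2[C@@H](/C=C(\C)[C@@H](O[Si](C)(C)C(C)(C)C)C/C=C\1C)OC(=O)[C@H]2C
A1 | alternative 1 | open-chain ynal: (6S,7S,9S,11R)-9-acetoxy-6-(prop-1-yn-1-yl)-12,6-olide with Z-C1=C10 and a C3 aldehyde | CC(=O)O[C@@H](C[C@@H]1[C@@H](C#CC)OC(=O)[C@@H]1C)/C(C)=C\CC=O
A2 | alternative 1 | (3S,6S,7S,9S,11R)-9-acetoxy-3-[(triethylsilyl)oxy]germacra-1(10)Z,4E-dien-12,6-olide | CC(=O)O[C@H]1C[C@@H]2[C@@H](/C=C(\C)[C@@H](O[Si](CC)(CC)CC)C/C=C\1C)OC(=O)[C@@H]2C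
A3 | alternative 2 | trans-decalin hydroxy mesylate (C4–C9 bonded; C9 tertiary OH, C4 angular methyl, C5 equatorial mesylate, C3 TBS ether, C1=C10 in the ring, 12,6-lactone) | O[C@]12C[C@@H]3[C@@H]([C@@H](OS(C)(=O)=O)[C@]1(C)[C@@H](O[Si](C)(C)C(C)(C)C)CC=C2C)OC(=O)[C@@H]3C
A4 | alternative 2 | (3S,6S,7S,11R)-3-[(tert-butyldimethylsilyl)oxy]-9-oxogermacra-1(10)Z,4E-dien-12,6-olide | O=C1C[C@@H]2[C@@H](/C=C(\C)[C@@H](O[Si](C)(C)C(C)(C)C)C/C=C\1C)OC(=O)[C@@H]2C
A5 | alternative 3 | cis-anti-cis photoadduct (cyclohexanone C5–C10 fused to a bicyclo[2.2.0]hexane C10–C1–C4–C5 / C1–C2–C3–C4, C3 acetate, 12,6-lactone) | O=C1C[C@@H]2[C@@H]([C@@H]3[C@@]1(C)[C@H]1C[C@H](OC(C)=O)[C@]13C)OC(=O)[C@@H]2C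
A6 | alternative 3 | (3S,6S,7S,11R)-3-acetoxy-9-oxogermacra-1(10)Z,4E-dien-12,6-olide | O=C1C[C@@H]2[C@@H](/C=C(\C)[C@@H](OC(C)=O)C/C=C\1C)OC(=O)[C@@H]2C
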